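A small charge of protic impurity, half of the starting material by concentration, can take product away from these flasks.

the same everywhere: starting material 0.050 M; partner 1.05 equiv; protic impurity 0.0250 M; time 10 min
- maple: temperature 30 °C
- ash: temperature 90 °C
- elm: temperature 60 °C

    starting material → open intermediate (k1 = 0.0099 s⁻¹, Ea1 = 96.0 kJ mol⁻¹)
    partner → second intermediate (k2 = 0.0047 s⁻¹, Ea2 = 83.0 kJ mol⁻¹)
    open intermediate + second intermediate → product (k3 = 5.3 M⁻¹ s⁻¹, Ea3 = 53.0 kJ mol⁻¹)
    open intermediate → decomposed reagent (k4 = 0.0040 s⁻¹, Ea4 = 102 kJ mol⁻¹)
    starting material + protic impurity → quenched substrate (k5 = 0.16 M⁻¹ s⁻¹, Ea5 = 51.0 kJ mol⁻¹)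
    (constants at 60 °C)

- the list of constants is for 60 °C, to be carried to other temperatures by the activation energies

- the best flask by amount of product, in percent of the starting material charged; "all alike" if 1.5 percentage points covers them all (maple / ash / elm / all alike)
- amount of product at the end, in percent of the starting material charged, maple
- amount of product at the end, in percent of the starting material charged, ash
- amount of product at the end, in percent of the starting material charged, elm

Follow one molecule through elm. At the first fork it opens by itself or meets the impurity, and its chance of opening with the full charge of impurity present is

0.712

The opened molecule then couples with second intermediate or decomposes. To weigh that fork, take the moment one lifetime of the starting material has passed: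

lifetime 71.9 s
opened by then 0.0225 M
made into second intermediate by then 0.0151 M
open intermediate waiting 0.00745 M

Second intermediate lasts 25.3 s among those waiting, shorter than that lifetime, so I let it couple as fast as partner feeds it. Each waiting molecule then couples at

0.0236 s⁻¹

against 0.0040 s⁻¹ for decomposing, a coupling chance of 0.855. The two chances multiply to 60.9% product in elm.

The weak link is the full charge of impurity, since quenching uses it up. Reckoned with that first chance, 0.0106 M stays at the end, which makes my mean [protic impurity] 0.0178 M. Call the opening chance, the chance of opening rather than being quenched at that mean:

0.777

Run through the same lines, this gives a lifetime of 78.4 s, 0.00836 M waiting, a coupling chance of 0.836, and 64.9% product in elm. That is my number.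

For maple, the half-life of step 1 at 30 °C is 36.0 min, longer than the 10 min allowed, so maple stays far behind elm. For ash I give no number.

The forecast puts elm first, with maple 7.5%, ash 59% and elm 63%, expecting “elm and ash to land close, with elm slightly ahead”. For elm my figure stands above the forecast's.

The simulation gives elm as the best flask: maple 7.35%, ash 58.4%, elm 64.9%. Elm leads ash by 6.5 percentage points, clear of the 1.5 points margin. In elm, opening outran quenching 2.5 to one at the start and 4.6 to one at 10.0 min, and the opening chance, 3.48 to one, lies between them. Elm holds 23.1% quenched substrate, against the 22.3% that chance loses.

Take the neighbour at 45 °C. There step 1 runs at 0.00193 s⁻¹ and quenching at 0.0672 M⁻¹ s⁻¹, so the chance at full impurity is 0.535. At that full pace 11.5% of the starting material is still unused after 10 min, so I count quenching on the used part, and the opening chance at the mean is 0.662. The neighbour ends with 43.4% product and 18% starting material left, and 63.7% of what it used escaped quenching.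

All constants belong to no real substance; the rest is arithmetic.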